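**Retrosynthetic overview**
- The target is reached by two acylations and a desilylation from a 2α-silyloxy-labda-7,13E-diene-15,19-diol, which comes from the bicyclic C19 methyl ester by hydride reduction.
- Key disconnection: the C4–C5 and C9–C10 bonds. Rings A and then B form in one operation from a linear geranylgeranyl-type C20 tetraene, folded head-to-tail (chair–chair) as in the labda-7,13-dienyl diphosphate cyclase.
- In that step H• transfer to a terminal methacrylate stands in for protonation, and loss of PhSO2• from C7 stands in for loss of H-7, so only the Δ7 alkene can form.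
- The single stereocentre of the acyclic precursor (C2–O) comes from a catalytic asymmetric 2-(methoxycarbonyl)allylation of a C16 aldehyde, and it directs the folding.
- The C6–C7 bond comes from alkylating 8-(phenylsulfonyl)geranyl acetate (from geranyl acetate) with (E)-5-bromo-3-methylpent-3-en-1-ol (from but-3-yn-1-ol).

Assumption: the SMILES is read as the normal-series labdane (2R,4S,5R,9S,10R,13E), i.e. 2α-OH, 19-O-isovaleryl, 15-O-(methyl succinyl). The sulfone-bearing carbon of the acyclic intermediates is carried as a ~1:1 epimer mixture that is erased in step 8. In step 7 the ligand antipode that gives the (R)-carbinol is used; the sense must be confirmed (Mosher ester).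

**Route**

Step 1
Reactants: 1 geranyl acetate
Product: 2 (2E,6E)-8-hydroxy-3,7-dimethylocta-2,6-dien-1-yl acetate
Conditions: SeO2 (0.1 equiv), t-BuOOH (3 equiv), salicylic acid (0.1 equiv), CH2Cl2, 0 °C→rt
Reagents that add atoms: selenium dioxide O=[Se]=O (O-atom carrier); tert-butyl hydroperoxide CC(C)(C)OO (terminal oxidant)
Why: Sharpless–Umbreit SeO2 allylic oxidation (ene then [2,3] shift) attacks only the E-methyl of the electron-rich terminal alkene; the acetate-bearing alkene is deactivated.

Step 2
Reactants: 2 (2E,6E)-8-hydroxy-3,7-dimethylocta-2,6-dien-1-yl acetate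
Product: 4 (2E,6E)-3,7-dimethyl-8-(phenylsulfonyl)octa-2,6-dien-1-yl acetate, via allylic mesylate 3 (not isolated)
Conditions: MsCl, Et3N, THF, −40→0 °C; then PhSO2Na, n-Bu4NI (cat.), DMF, rt
Reagents that add atoms: methanesulfonyl chloride CS(=O)(=O)Cl (atoms in 3 only); sodium benzenesulfinate [Na+].[O-]S(=O)c1ccccc1
Why: Mesylation followed by SN2 S-alkylation of the sulfinate in DMF gives the primary allyl sulfone without touching either alkene geometry.

Step 3
Reactants: 5 but-3-yn-1-ol
Product: 8 (E)-3-methylpent-2-ene-1,5-diol, via alkenylalane 6 (not isolated), via lithium alanate 7 (not isolated)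
Conditions: Me3Al (3 equiv), Cp2ZrCl2 (0.25 equiv), CH2Cl2, 0 °C→rt; n-BuLi, THF, −78 °C; (CH2O)n, →rt; aq. Rochelle salt
Reagents that add atoms: trimethylaluminium C[Al](C)C; formaldehyde C=O (as paraformaldehyde); n-butyllithium [Li]CCCC (atoms in 7 only)
Why: Negishi Zr-catalysed syn-carboalumination puts Me on the internal and Al on the terminal alkyne carbon, and the alanate is hydroxymethylated with retention, which fixes the E-trisubstituted alkene.

Step 4
Reactants: 8 (E)-3-methylpent-2-ene-1,5-diol
Product: 9 (E)-5-bromo-3-methylpent-3-en-1-ol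
Conditions: NBS, Me2S, CH2Cl2, −20→0 °C
Reagents that add atoms: N-bromosuccinimide O=C1CCC(=O)N1Br
Why: Corey–Kim halogenation converts only the allylic hydroxyl; the E-alkene prevents the bromo alcohol from cyclising on itself.

Step 5
Reactants: 4 (2E,6E)-3,7-dimethyl-8-(phenylsulfonyl)octa-2,6-dien-1-yl acetate; 9 (E)-5-bromo-3-methylpent-3-en-1-ol
Product: 11 (2E,6E,10E)-13-hydroxy-3,7,11-trimethyl-8-(phenylsulfonyl)trideca-2,6,10-trien-1-yl acetate (C8 epimers ~1:1), via lithiated sulfone 10 (not isolated)
Conditions: LiHMDS (1.05 equiv), THF/DMPU, −78 °C; then 9, −78→−40 °C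
Reagents that add atoms: lithium bis(trimethylsilyl)amide [Li]N([Si](C)(C)C)[Si](C)(C)C (Li in 10 only)
Why: Biellmann/Julia-type α-alkylation of a lithiated allyl sulfone by a primary allylic bromide (SN2); the carbanion is far less basic than an alkoxide and at −78 °C alkylates faster than it acylates, so the free OH and the acetate survive, and the new sulfone stereocentre is irrelevant.

Step 6
Reactants: 11 (2E,6E,10E)-13-hydroxy-3,7,11-trimethyl-8-(phenylsulfonyl)trideca-2,6,10-trien-1-yl acetate
Product: 12 (2E,6E,10E)-3,7,11-trimethyl-13-oxo-8-(phenylsulfonyl)trideca-2,6,10-trien-1-yl acetate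
Conditions: Dess–Martin periodinane, NaHCO3, CH2Cl2, 0 °C; used crude
Reagents that add atoms: none
Why: Buffered Dess–Martin oxidation gives the β,γ-unsaturated aldehyde under non-acidic, non-basic conditions, so the alkene does not move into conjugation.

Step 7
Reactants: 12 (2E,6E,10E)-3,7,11-trimethyl-13-oxo-8-(phenylsulfonyl)trideca-2,6,10-trien-1-yl acetate; 13 methyl 2-(bromomethyl)acrylate
Product: 14 methyl (4R,6E,10E,14E)-16-acetoxy-6,10,14-trimethyl-2-methylidene-9-(phenylsulfonyl)-4-(triethylsilyloxy)hexadeca-6,10,14-trienoate (C9 epimers)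
Conditions: CrCl2 (10 mol %), chiral carbazole-bis(oxazoline) ligand (12 mol %), Mn, Et3SiCl, i-Pr2NEt (cat.), THF, rt
Reagents that add atoms: chlorotriethylsilane CC[Si](Cl)(CC)CC
Why: Catalytic asymmetric Nozaki–Hiyama (Cr) 2-(alkoxycarbonyl)allylation: the ligand-bound allylchromium adds to one aldehyde face through a closed transition state to set the (R)-carbinol (C2 of the target), and Et3SiCl cleaves the Cr–O bond, which turns the catalyst over and releases the product as its TES ether so it cannot lactonise.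

Step 8
Reactants: 14 methyl (4R,6E,10E,14E)-16-acetoxy-6,10,14-trimethyl-2-methylidene-9-(phenylsulfonyl)-4-(triethylsilyloxy)hexadeca-6,10,14-trienoate
Product: 15 methyl (13E)-15-acetoxy-2α-(triethylsilyloxy)labda-7,13-dien-19-oate (2R,4S,5R,9S,10R)
Conditions: Fe(acac)3 (30 mol %), Ph(i-PrO)SiH2 (2 equiv, slow addition), i-PrOH/THF, 0.005 M, degassed, 25 °C
Reagents that add atoms: none
Why: Proposed new method: Fe–H transfers H• to the unhindered methacrylate CH2 to give the ester-stabilised tertiary C4 radical, which closes 6-endo on C5=C10 and then 6-endo on the allyl sulfone through a chair–chair array in which the C2–OSiEt3 group is equatorial (an axial one would be 1,3-diaxial to both C20 and C19, so this fixes 5α-H, 10β-Me, 9α-H from the one existing centre) and the flat CO2Me, not CH3, sits axial opposite C20 (4β-CO2Me, estimated ~5:1), after which the C8 radical expels PhSO2• to give only the Δ7 alkene and Fe(II) reduces PhSO2• to sulfinate to close the cycle; the closest known reaction types are Fe/Mn-hydride MHAT radical cyclisations, Snider-type 6-endo/6-endo polyene bicyclisations of α-carbonyl radicals (axial C4 ester) and radical allylation by β-sulfonyl fragmentation of allyl sulfones.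

Step 9
Reactants: 15 methyl (13E)-15-acetoxy-2α-(triethylsilyloxy)labda-7,13-dien-19-oate
Product: 16 (13E)-2α-(triethylsilyloxy)labda-7,13-diene-15,19-diol
Conditions: LiAlH4, THF, 0 °C→rt
Reagents that add atoms: none
Why: Hydride reduction takes the hindered axial methyl ester to the C19 carbinol and cleaves the acetate in the same operation; the silyl ether and both alkenes are inert and no stereocentre is touched.

Step 10
Reactants: 16 (13E)-2α-(triethylsilyloxy)labda-7,13-diene-15,19-diol; 17 methyl 4-chloro-4-oxobutanoate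
Product: 18 methyl (13E)-19-hydroxy-2α-(triethylsilyloxy)labda-7,13-dien-15-yl butanedioate
Conditions: 17 (1.05 equiv), 2,4,6-collidine, CH2Cl2, −78→−40 °C
Reagents that add atoms: none
Why: Kinetic acylation with an acid chloride and collidine at low temperature selects the unhindered allylic primary OH over the axial neopentyl C19–OH, which is 1,3-diaxial to C20.

Step 11
Reactants: 18 methyl (13E)-19-hydroxy-2α-(triethylsilyloxy)labda-7,13-dien-15-yl butanedioate; 19 3-methylbutanoyl chloride
Product: 21 methyl (13E)-2α-hydroxy-19-(3-methylbutanoyloxy)labda-7,13-dien-15-yl butanedioate (CNP0118741.1), via triethylsilyl ether 20 (not isolated)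
Conditions: 19 (3 equiv), pyridine, DMAP (cat.), CH2Cl2, 0 °C→rt; then HF·pyridine, THF, 0 °C→rt
Reagents that add atoms: none
Why: DMAP-catalysed acylation of the only free (neopentyl) hydroxyl, then buffered fluoride cleavage of the Si–O bond in the same flask, frees the 2α-OH without touching either ester or any stereocentre.

**Compound list**
1 | geranyl acetate, (2E)-3,7-dimethylocta-2,6-dien-1-yl acetate | CC(=O)OC/C=C(\C)CCC=C(C)C | starting material
2 | (2E,6E)-8-hydroxy-3,7-dimethylocta-2,6-dien-1-yl acetate | CC(=O)OC/C=C(\C)CC/C=C(\C)CO | intermediate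
3 | (2E,6E)-3,7-dimethyl-8-(methylsulfonyloxy)octa-2,6-dien-1-yl acetate | CC(=O)OC/C=C(\C)CC/C=C(\C)COS(C)(=O)=O | intermediate
4 | (2E,6E)-3,7-dimethyl-8-(phenylsulfonyl)octa-2,6-dien-1-yl acetate | CC(=O)OC/C=C(\C)CC/C=C(\C)CS(=O)(=O)c1ccccc1 | intermediate
5 | but-3-yn-1-ol | C#CCCO | starting material
6 | (E)-alkenyl(dimethyl)alane, Al cis to the new methyl, as its O-dimethylaluminium alkoxide | C[Al](C)/C=C(\C)CCO[Al](C)C | intermediate
7 | lithium n-butyl(dimethyl)alkenylalanate of 6 | [Li+].CCCC[Al-](C)(C)/C=C(\C)CCO[Al](C)C | intermediate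
8 | (E)-3-methylpent-2-ene-1,5-diol | OC/C=C(\C)CCO | intermediate
9 | (E)-5-bromo-3-methylpent-3-en-1-ol | BrC/C=C(\C)CCO | intermediate
10 | α-lithio derivative of sulfone 4 | CC(=O)OC/C=C(\C)CC/C=C(\C)C([Li])S(=O)(=O)c1ccccc1 | intermediate
11 | (2E,6E,10E)-13-hydroxy-3,7,11-trimethyl-8-(phenylsulfonyl)trideca-2,6,10-trien-1-yl acetate (8RS) | CC(=O)OC/C=C(\C)CC/C=C(\C)C(C/C=C(\C)CCO)S(=O)(=O)c1ccccc1 | intermediate
12 | (2E,6E,10E)-3,7,11-trimethyl-13-oxo-8-(phenylsulfonyl)trideca-2,6,10-trien-1-yl acetate (8RS) | CC(=O)OC/C=C(\C)CC/C=C(\C)C(C/C=C(\C)CC=O)S(=O)(=O)c1ccccc1 | intermediate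
13 | methyl 2-(bromomethyl)acrylate | C=C(CBr)C(=O)OC | starting material
14 | methyl (4R,6E,10E,14E)-16-acetoxy-6,10,14-trimethyl-2-methylidene-9-(phenylsulfonyl)-4-(triethylsilyloxy)hexadeca-6,10,14-trienoate (9RS) | CC(=O)OC/C=C(\C)CC/C=C(\C)C(C/C=C(\C)C[C@@H](O[Si](CC)(CC)CC)CC(=C)C(=O)OC)S(=O)(=O)c1ccccc1 | intermediate
15 | methyl (13E)-15-acetoxy-2α-(triethylsilyloxy)labda-7,13-dien-19-oate; 4β-CO2Me, 5α-H, 9α-H, 10β-Me | CC(=O)OC/C=C(\C)CC[C@H]1C(C)=CC[C@H]2[C@@](C)(C(=O)OC)C[C@H](O[Si](CC)(CC)CC)C[C@]12C | intermediate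
16 | (13E)-2α-(triethylsilyloxy)labda-7,13-diene-15,19-diol | OC/C=C(\C)CC[C@H]1C(C)=CC[C@H]2[C@@](C)(CO)C[C@H](O[Si](CC)(CC)CC)C[C@]12C | intermediate
17 | methyl 4-chloro-4-oxobutanoate | COC(=O)CCC(Cl)=O | starting material
18 | methyl (13E)-19-hydroxy-2α-(triethylsilyloxy)labda-7,13-dien-15-yl butanedioate | COC(=O)CCC(=O)OC/C=C(\C)CC[C@H]1C(C)=CC[C@H]2[C@@](C)(CO)C[C@H](O[Si](CC)(CC)CC)C[C@]12C | intermediate
19 | 3-methylbutanoyl chloride | CC(C)CC(Cl)=O | starting material
20 | methyl (13E)-19-(3-methylbutanoyloxy)-2α-(triethylsilyloxy)labda-7,13-dien-15-yl butanedioate | COC(=O)CCC(=O)OC/C=C(\C)CC[C@H]1C(C)=CC[C@H]2[C@@](C)(COC(=O)CC(C)C)C[C@H](O[Si](CC)(CC)CC)C[C@]12C | intermediate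
21 | methyl (13E)-2α-hydroxy-19-(3-methylbutanoyloxy)labda-7,13-dien-15-yl butanedioate, (2R,4S,5R,9S,10R) | COC(=O)CCC(=O)OC/C=C(\C)CC[C@H]1C(C)=CC[C@H]2[C@@](C)(COC(=O)CC(C)C)C[C@H](O)C[C@]12C | target

**Step count and risks**

Total steps: 11 (steps 2, 3 and 11 are one-pot, two-stage operations). Longest linear sequence: 9 (1→2→5→6→7→8→9→10→11, or equally 3→4→5→…→11).

Steps most likely to fail:

1. Step 8 (key bicyclisation). Three things can go wrong:
   - Fe–H must choose the methacrylate over three trisubstituted alkenes, and the C4 radical must cyclise before it is reduced.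
   - The axial-ester preference at C4 is only an estimate.
   - The C7 epimer whose sulfonyl group is equatorial in the chair fragments more slowly and could leak into tricyclisation onto the Δ13 alkene.

   Fallback, setting out from 14 and returning at 15: run a reductant-free sulfonyl-radical chain (PhSO2Na/AcOH 10 mol %, dilauroyl peroxide 10 mol %, benzene, 80 °C, 0.005 M). PhSO2• adds to the methacrylate CH2, the same 6-endo/6-endo cascade follows, and the C8 radical expels PhSO2• to carry the chain. This group-transfer cycloisomerisation gives methyl (13E)-15-acetoxy-18-(phenylsulfonyl)-2α-(triethylsilyloxy)labda-7,13-dien-19-oate F1. Reductive desulfonylation (6 % Na/Hg, Na2HPO4, MeOH/THF, −20 °C) turns C18 into the methyl group of 15.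

2. Step 7 (asymmetric allylation). The β,γ-unsaturated aldehyde 12 can slip into conjugation, and the enantiomeric purity of the whole series rests on this one step (about 90 % ee expected for an α-unbranched aldehyde; upgrade by crystallising diol 16 if needed). Fallback, setting out from 11 and returning at 14: an alcohol-level Krische coupling, so that the aldehyde is never isolated. Conditions are [Ir(cod)Cl]2, a chiral SEGPHOS-type ligand, 4-chloro-3-nitrobenzoic acid, Cs2CO3 (cat.) and methyl 2-{[(tert-butoxycarbonyl)oxy]methyl}acrylate in THF at 60 °C. This gives methyl (4R,6E,10E,14E)-16-acetoxy-4-hydroxy-6,10,14-trimethyl-2-methylidene-9-(phenylsulfonyl)hexadeca-6,10,14-trienoate F2, which is silylated (Et3SiCl, imidazole, CH2Cl2, 0 °C) to 14.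

3. Step 5 (fragment coupling). The sulfonyl carbanion may be quenched by the free hydroxyl or may attack the acetate. Fallback, setting out from 9 and returning at 11: first silylate 9 (TBSCl, imidazole) to (E)-[(5-bromo-3-methylpent-3-en-1-yl)oxy](tert-butyl)dimethylsilane F3. Alkylate lithiated sulfone 10 with F3 by inverse addition at −78 °C to give the TBS ether of 11, (2E,6E,10E)-13-(tert-butyldimethylsilyloxy)-3,7,11-trimethyl-8-(phenylsulfonyl)trideca-2,6,10-trien-1-yl acetate F4. Remove the silyl group with HF·pyridine in THF to rejoin at 11.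

**Further compounds**
F1 | step 8 | methyl (13E)-15-acetoxy-18-(phenylsulfonyl)-2α-(triethylsilyloxy)labda-7,13-dien-19-oate | CC(=O)OC/C=C(\C)CC[C@H]1C(C)=CC[C@H]2[C@@](CS(=O)(=O)c3ccccc3)(C(=O)OC)C[C@H](O[Si](CC)(CC)CC)C[C@]12C
F2 | step 7 | methyl (4R,6E,10E,14E)-16-acetoxy-4-hydroxy-6,10,14-trimethyl-2-methylidene-9-(phenylsulfonyl)hexadeca-6,10,14-trienoate | CC(=O)OC/C=C(\C)CC/C=C(\C)C(C/C=C(\C)C[C@@H](O)CC(=C)C(=O)OC)S(=O)(=O)c1ccccc1
F3 | step 5 | (E)-[(5-bromo-3-methylpent-3-en-1-yl)oxy](tert-butyl)dimethylsilane | BrC/C=C(\C)CCO[Si](C)(C)C(C)(C)C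
F4 | step 5 | (2E,6E,10E)-13-(tert-butyldimethylsilyloxy)-3,7,11-trimethyl-8-(phenylsulfonyl)trideca-2,6,10-trien-1-yl acetate | CC(=O)OC/C=C(\C)CC/C=C(\C)C(C/C=C(\C)CCO[Si](C)(C)C(C)(C)C)S(=O)(=O)c1ccccc1
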